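**Strategy.** The carbocycle is cut into a dimethylmalonyl unit (C-4, C-5, C-6; benzofuran numbering) and a three-carbon bis-nucleophile (C-3a, C-7a, C-7) that already sits on the chiral dihydrofuran. The key step exploits the β-triketone of the six-membered ring: C-7, between the enol-ether carbon C-7a and the isobutyryl carbonyl, is doubly activated, and C-6 is a ketone flanked by the non-enolisable quaternary C-5. In one operation a 2-(2-silyloxyalkenyl)-4,5-dihydrofuran is C-acylated at C-3a by a dimethylmalonyl half-ester chloride, and the keto ester so formed is closed by a Dieckmann condensation from C-7 onto the ester carbon (C-6). Both stereocentres come from one Sharpless epoxidation of geraniol.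

Key step: step 5

Remark: ethyl 3-chloro-2,2-dimethyl-3-oxopropanoate is taken as a catalogue reagent (otherwise one step from the commercial half ester with oxalyl chloride); β-dicarbonyl compounds are drawn as one tautomer.

Step 1
Reactants: 1 geraniol
Product: 2 [(2R,3R)-3-methyl-3-(4-methylpent-3-en-1-yl)oxiran-2-yl]methanol
Conditions: Ti(OiPr)4 (5 mol%), D-(−)-diethyl tartrate (6 mol%), t-BuOOH (1.5 equiv), 4 Å molecular sieves, CH2Cl2, −20 °C
Reagents that add atoms: tert-butyl hydroperoxide, CC(C)(C)OO
Why: Sharpless asymmetric epoxidation, in which the allylic hydroxyl binds to the titanium tartrate so that only the 2,3-alkene reacts, and the D-(−)-tartrate directs oxygen to the face of the E-alkene that gives the trans (2R,3R)-epoxide, which carries both stereocentres of the target (the CH–O carbon is inverted in step 3, the methyl-bearing carbon is kept).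

Step 2
Reactants: 2 [(2R,3R)-3-methyl-3-(4-methylpent-3-en-1-yl)oxiran-2-yl]methanol
Product: 3 [(2R,3R)-3-methyl-3-(4-methylpent-3-en-1-yl)oxiran-2-yl]methyl 4-methylbenzenesulfonate
Conditions: TsCl (1.2 equiv), Et3N (1.5 equiv), DMAP (5 mol%), CH2Cl2, 0 °C
Reagents that add atoms: 4-methylbenzenesulfonyl chloride, Cc1ccc(cc1)S(=O)(=O)Cl
Why: DMAP-catalysed O-sulfonylation of the primary alcohol under amine base leaves the epoxide and both stereocentres untouched and turns C-1 into an SN2 electrophile.

Step 3
Reactants: 3 [(2R,3R)-3-methyl-3-(4-methylpent-3-en-1-yl)oxiran-2-yl]methyl 4-methylbenzenesulfonate; 4 5-methylhexane-2,4-dione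
Product: 6 (1E)-1-[(5S)-5-[(2R)-2-hydroxy-6-methylhept-5-en-2-yl]oxolan-2-ylidene]-3-methylbutan-2-one, via epoxy diketone 5 (not isolated)
Conditions: 4, LiN(iPr)2 (2.2 equiv), THF, 0 °C; 3, −78 → 0 °C; LiClO4 (2 equiv), 20 → 45 °C; H2O
Reagents that add atoms: none
Why: Domino C-alkylation/O-cyclisation of a 1,3-diketone dianion with a 1,2-dielectrophile, in which the terminal CH2 of the dianion (the future C-3a) displaces the primary tosylate by SN2 and the lithium diketonate 5 then opens the Li+-activated epoxide through its proximal oxygen by 5-exo-tet attack at the secondary carbon with inversion (R to S, while the tertiary carbinol keeps its C–O bond and stays R), the competing C-cyclisation being a disfavoured 5-(enolendo)-exo-tet closure.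

Step 4
Reactants: 6 (1E)-1-[(5S)-5-[(2R)-2-hydroxy-6-methylhept-5-en-2-yl]oxolan-2-ylidene]-3-methylbutan-2-one
Product: 7 trimethyl{[(1Z)-3-methyl-1-[(5S)-5-[(2R)-6-methyl-2-(trimethylsilyloxy)hept-5-en-2-yl]-4,5-dihydrofuran-2-yl]but-1-en-2-yl]oxy}silane
Conditions: TMSOTf (2.5 equiv), Et3N (4 equiv), CH2Cl2, 0 → 20 °C; pentane extraction, used crude
Reagents that add atoms: trimethylsilyl trifluoromethanesulfonate, C[Si](C)(C)OS(=O)(=O)C(F)(F)F
Why: Soft enolisation of a vinylogous ester, in which O-silylation gives a silyloxy-substituted oxocarbenium ion that should lose a proton from the ring CH2 next to the oxocarbenium carbon and not from the hindered isopropyl methine (the preference for the linearly conjugated dienol ether that silyl triflate and amine show with enones), while the tertiary alcohol is silylated in the same operation and no stereocentre is touched.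

Step 5
Reactants: 7 trimethyl{[(1Z)-3-methyl-1-[(5S)-5-[(2R)-6-methyl-2-(trimethylsilyloxy)hept-5-en-2-yl]-4,5-dihydrofuran-2-yl]but-1-en-2-yl]oxy}silane; 8 ethyl 3-chloro-2,2-dimethyl-3-oxopropanoate
Product: 11 (2S,7Z)-2-[(2R)-2-hydroxy-6-methylhept-5-en-2-yl]-7-(1-hydroxy-2-methylpropylidene)-5,5-dimethyl-2,3-dihydro-1-benzofuran-4,6(5H,7H)-dione (the target), via silylated keto ester 9 (not isolated), via silylated trione 10 (not isolated)
Conditions: 8 (1.0 equiv), TMSOTf (10 mol%), CH2Cl2, −78 → 20 °C; evaporate; KOtBu (2.5 equiv), THF, 0 → 20 °C; 1 M HCl, THF, 0 °C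
Reagents that add atoms: none
Why: The terminal carbon of the 2-alkoxy-4-silyloxy-1,3-diene 7 (the future C-3a), which is the vinylogous position of the silyl enol ether and the β-carbon of the ring enol ether, attacks the acid chloride of 8 in a Mukaiyama-type C-acylation with loss of chlorotrimethylsilane, giving 9, in which C-7 has become a CH2 between the enol-ether carbon C-7a and the isobutyryl carbonyl. KOtBu then removes a proton from C-7, and the delocalised anion adds to the ester carbonyl and expels ethoxide, which forms the C-6–C-7 bond and closes the carbocycle. The closest known reaction types are the terminal acylation of 1,3-bis(silyloxy)-1,3-dienes by acid chlorides and the Dieckmann (intramolecular Claisen) closure of triketo esters to 2-acylcyclohexane-1,3,5-triones. The ring closes in the 6-(enolexo)-exo-trig mode, helped by the endocyclic C-3a=C-7a bond, which holds C-7 and the malonyl chain cis to each other; no stereocentre is formed and the two existing ones are remote from every anionic site. The step needs C-3a rather than C-7 or oxygen to be acylated first, which the largest HOMO coefficient at the diene terminus and the far higher reactivity of the acid chloride than of the ester in 8 should secure, and C- rather than O-acylation in the closure, which is secured because only C-7 can reach the ester through a six-membered ring (either oxygen would need a four- or an eight-membered one). The trione is the strongest acid in the flask, so its enolate is the thermodynamic sink that drives the condensation and shields the product from retro-Claisen cleavage until the acidic work-up frees the enol and the tertiary alcohol.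

**Compound list**

1 | geraniol, (2E)-3,7-dimethylocta-2,6-dien-1-ol | CC(C)=CCC/C(C)=C/CO | starting material
2 | [(2R,3R)-3-methyl-3-(4-methylpent-3-en-1-yl)oxiran-2-yl]methanol, (2R,3R)-2,3-epoxygeraniol | CC(C)=CCC[C@@]1(C)O[C@@H]1CO | intermediate
3 | [(2R,3R)-3-methyl-3-(4-methylpent-3-en-1-yl)oxiran-2-yl]methyl 4-methylbenzenesulfonate | CC(C)=CCC[C@@]1(C)O[C@@H]1COS(=O)(=O)c1ccc(C)cc1 | intermediate
4 | 5-methylhexane-2,4-dione | CC(C)C(=O)CC(C)=O | starting material
5 | 2-methyl-7-[(2R,3R)-3-methyl-3-(4-methylpent-3-en-1-yl)oxiran-2-yl]heptane-3,5-dione (lithium enolate in the flask) | CC(C)=CCC[C@@]1(C)O[C@@H]1CCC(=O)CC(=O)C(C)C | intermediate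
6 | (1E)-1-[(5S)-5-[(2R)-2-hydroxy-6-methylhept-5-en-2-yl]oxolan-2-ylidene]-3-methylbutan-2-one (alkene geometry without consequence) | CC(C)=CCC[C@@](C)(O)[C@@H]1CC/C(O1)=C\C(=O)C(C)C | intermediate
7 | trimethyl{[(1Z)-3-methyl-1-[(5S)-5-[(2R)-6-methyl-2-(trimethylsilyloxy)hept-5-en-2-yl]-4,5-dihydrofuran-2-yl]but-1-en-2-yl]oxy}silane | CC(C)=CCC[C@@](C)(O[Si](C)(C)C)[C@@H]1CC=C(O1)/C=C(\O[Si](C)(C)C)C(C)C | intermediate
8 | ethyl 3-chloro-2,2-dimethyl-3-oxopropanoate | CCOC(=O)C(C)(C)C(Cl)=O | starting material
9 | ethyl 2,2-dimethyl-3-[(5S)-2-(3-methyl-2-oxobutyl)-5-[(2R)-6-methyl-2-(trimethylsilyloxy)hept-5-en-2-yl]-4,5-dihydrofuran-3-yl]-3-oxopropanoate | CC(C)=CCC[C@@](C)(O[Si](C)(C)C)[C@@H]1CC(C(=O)C(C)(C)C(=O)OCC)=C(O1)CC(=O)C(C)C | intermediate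
10 | (2S,7Z)-7-(1-hydroxy-2-methylpropylidene)-5,5-dimethyl-2-[(2R)-6-methyl-2-(trimethylsilyloxy)hept-5-en-2-yl]-2,3-dihydro-1-benzofuran-4,6(5H,7H)-dione (potassium enolate in the flask) | CC(C)=CCC[C@@](C)(O[Si](C)(C)C)[C@@H]1CC2=C(O1)/C(=C(/O)C(C)C)C(=O)C(C)(C)C2=O | intermediate
11 | (2S,7Z)-2-[(2R)-2-hydroxy-6-methylhept-5-en-2-yl]-7-(1-hydroxy-2-methylpropylidene)-5,5-dimethyl-2,3-dihydro-1-benzofuran-4,6(5H,7H)-dione | CC(C)=CCC[C@@](C)(O)[C@@H]1CC2=C(O1)/C(=C(/O)C(C)C)C(=O)C(C)(C)C2=O | target

**Totals.** Total step count: 5. Longest linear sequence: 5 steps (1 → 2 → 3 → 6 → 7 → 11); 4 and 8 enter as purchased partners.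

**Steps most likely to fail**

Step 5 (key step). The acylation by the α,α-disubstituted acid chloride may be slow, so that protodesilylation of the diene back to 6, or acylation at a site other than C-3a, competes. The fallback sets out from 7 and comes back at 11. The diene 7 is joined to the malonyl unit by a vinylogous Mukaiyama aldol addition to ethyl 2,2-dimethyl-3-oxopropanoate (BF3·OEt2, CH2Cl2, −78 °C, then dilute HCl). With loss of both silyl groups this should give ethyl 3-hydroxy-3-[(2E,5S)-5-[(2R)-2-hydroxy-6-methylhept-5-en-2-yl]-2-(3-methyl-2-oxobutylidene)oxolan-3-yl]-2,2-dimethylpropanoate F1 as a mixture of epimers at the two new centres. Dess–Martin oxidation of the secondary alcohol (NaHCO3, CH2Cl2) removes both new centres and should give ethyl 3-[(5S)-5-[(2R)-2-hydroxy-6-methylhept-5-en-2-yl]-2-(3-methyl-2-oxobutyl)-4,5-dihydrofuran-3-yl]-2,2-dimethyl-3-oxopropanoate F2. This is closed with KOtBu in THF as in the second stage of step 5 to give 11.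

Step 4. Enolisation may turn toward the isopropyl methine and give the cross-conjugated diene, or the labile dienol ether may hydrolyse during isolation. The fallback sets out from 6 and comes back at 11 without any silyl diene. Ketone 6 is heated with dimethyl 2,2-dimethylmalonate and NaH (excess, trace MeOH) in THF. Under these equilibrating conditions the extended sodium enolate should undergo Claisen acylation at the ring CH2 to give methyl 3-[(5S)-5-[(2R)-2-hydroxy-6-methylhept-5-en-2-yl]-2-(3-methyl-2-oxobutyl)-4,5-dihydrofuran-3-yl]-2,2-dimethyl-3-oxopropanoate F3 (not isolated). Its Dieckmann closure from C-7 gives the enolate of 11. Acylation at the isopropyl methine would give a non-enolisable β-diketone that reverts by retro-Claisen cleavage, so the trione enolate is the only sink. This variant is held in reserve because the intermolecular Claisen step at the neopentyl-type ester is expected to be slow.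

Step 3. The strongly basic dianion may isomerise the epoxide instead of displacing the tosylate, or the Li+-activated epoxide may open at its tertiary carbon to give a six-membered ether. The fallback sets out from 3 and comes back at 6, making the C–O bond first under basic conditions. Dilithioacetate (acetic acid, LiN(iPr)2, 2 equiv, THF/DMPU) is alkylated by 3 to give 3-[(2R,3R)-3-methyl-3-(4-methylpent-3-en-1-yl)oxiran-2-yl]propanoic acid F4 as its carboxylate. On warming, the carboxylate oxygen should open the epoxide at the secondary carbon with inversion to give (5S)-5-[(2R)-2-hydroxy-6-methylhept-5-en-2-yl]oxolan-2-one F5. Claisen-type acylation of the kinetic lithium enolate of 3-methylbutan-2-one (3 equiv, THF, −78 → 0 °C) by this lactone should give (8S,9R)-8,9-dihydroxy-2,9,13-trimethyltetradec-12-ene-3,5-dione F6. Cyclodehydration with pyridinium 4-methylbenzenesulfonate (catalytic, CH2Cl2, 4 Å molecular sieves) through the five-membered hemiketal then gives 6.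

**Further compounds**

F1 | step 5 | ethyl 3-hydroxy-3-[(2E,5S)-5-[(2R)-2-hydroxy-6-methylhept-5-en-2-yl]-2-(3-methyl-2-oxobutylidene)oxolan-3-yl]-2,2-dimethylpropanoate (epimers at the two new centres) | CC(C)=CCC[C@@](C)(O)[C@@H]1CC(C(O)C(C)(C)C(=O)OCC)/C(O1)=C\C(=O)C(C)C
F2 | step 5 | ethyl 3-[(5S)-5-[(2R)-2-hydroxy-6-methylhept-5-en-2-yl]-2-(3-methyl-2-oxobutyl)-4,5-dihydrofuran-3-yl]-2,2-dimethyl-3-oxopropanoate | CC(C)=CCC[C@@](C)(O)[C@@H]1CC(C(=O)C(C)(C)C(=O)OCC)=C(O1)CC(=O)C(C)C
F3 | step 4 | methyl 3-[(5S)-5-[(2R)-2-hydroxy-6-methylhept-5-en-2-yl]-2-(3-methyl-2-oxobutyl)-4,5-dihydrofuran-3-yl]-2,2-dimethyl-3-oxopropanoate | CC(C)=CCC[C@@](C)(O)[C@@H]1CC(C(=O)C(C)(C)C(=O)OC)=C(O1)CC(=O)C(C)C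
F4 | step 3 | 3-[(2R,3R)-3-methyl-3-(4-methylpent-3-en-1-yl)oxiran-2-yl]propanoic acid | CC(C)=CCC[C@@]1(C)O[C@@H]1CCC(=O)O
F5 | step 3 | (5S)-5-[(2R)-2-hydroxy-6-methylhept-5-en-2-yl]oxolan-2-one | CC(C)=CCC[C@@](C)(O)[C@@H]1CCC(=O)O1
F6 | step 3 | (8S,9R)-8,9-dihydroxy-2,9,13-trimethyltetradec-12-ene-3,5-dione | CC(C)=CCC[C@@](C)(O)[C@@H](O)CCC(=O)CC(=O)C(C)C
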